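The plan rests on reconnecting C4 to C8 of the target (germacrane numbering): the 8-oxygen lies 1,3 to the C4=C5 double bond, and C4 and C9 sit next to the ether bridgeheads C3 and C10, so this bond turns the oxygen-bridged ten-membered ring into a cyclopentane fused to an 8-oxabicyclo[3.2.1]octan-3-one, the adduct of a furan and an oxyallyl cation. In the forward sense one alkoxide-triggered Wharton–Grob fragmentation cuts that bond, merges the five- and seven-membered carbocycles into the cyclodecene, and delivers the C8 ketone and the 4Z alkene together. Its precursor is a tricyclic tertiary C8 alcohol carrying a C5 mesylate, quaternary C4 and the exo-methylene ester on C7.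

Key step: step 17

Remark on conventions: germacrane numbering of the target (C1–C15, ether oxygen between C3 and C10) is used for all intermediates; exo is the face of the oxabicycle turned to the oxygen bridge, endo the face turned to the other carbon bridge; racemates are drawn as the enantiomer that is carried on; PMB = 4-methoxybenzyl, MOM = methoxymethyl.

Assumption: one hand of the chiral lithium amide is taken to select the drawn enantiomer of the racemic saturated bicyclic ketone; the sense of chiral recognition is not assigned in advance.

**Route**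

Step 1
Reactants: 1 2-methyltetrahydrofuran-3-one (racemic)
Product: 2 2-methyl-3-(trimethylsilyloxy)-2,5-dihydrofuran (racemic)
Conditions: LiN(i-Pr)2, THF, −78 °C; Me3SiCl, −78 °C to 0 °C
Reagents that add atoms: chlorotrimethylsilane, C[Si](C)(C)Cl
Why: Kinetic enolisation with the hindered amide removes a C4 hydrogen in preference to the more hindered α-alkoxy C2 hydrogen and O-silylation traps the enolate (kinetic silyl enol ether formation); the existing stereocentre is irrelevant because step 3 destroys it.

Step 2
Reactants: 2 2-methyl-3-(trimethylsilyloxy)-2,5-dihydrofuran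
Product: 3 2-methylfuran-3(2H)-one (racemic)
Conditions: Pd(OAc)2 (1 equiv), MeCN, rt
Reagents that add atoms: none
Why: Saegusa–Ito dehydrogenation: the palladium enolate formed from the silyl enol ether undergoes β-hydride elimination toward C5 and gives the vinylogous ester.

Step 3
Reactants: 3 2-methylfuran-3(2H)-one
Product: 4 3-(methoxymethoxy)-2-methylfuran
Conditions: KN(SiMe3)2, THF–DMPU, −78 °C; MOMCl, −78 °C to 0 °C
Reagents that add atoms: chloromethyl methyl ether, COCCl
Why: Deprotonation at C2 gives the aromatic furan-3-olate and the hard electrophile MOMCl reacts at oxygen (enolate O-alkylation), the path that keeps the furan aromatic.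

Step 4
Reactants: 4 3-(methoxymethoxy)-2-methylfuran; 5 1,1,3-trichloroacetone
Product: 7 2,4-dichloro-7-(methoxymethoxy)-1-methyl-8-oxabicyclo[3.2.1]oct-6-en-3-one (racemic; chloro epimers), via dichloro-oxyallyl cation 6 (not isolated)
Conditions: Et3N, CF3CH2OH, 0 °C to rt
Reagents that add atoms: none
Why: [4+3] cycloaddition of an oxyallyl cation with a furan: amine-induced loss of HCl from 5 in the ionising solvent gives cation 6, which bonds first to the methyl-bearing α-carbon of the electron-rich furan and then closes at the other α-carbon, so the two bridgeheads are necessarily cis while the chlorine-bearing centres are irrelevant.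

Step 5
Reactants: 7 dichloro cycloadduct
Product: 8 7-(methoxymethoxy)-1-methyl-8-oxabicyclo[3.2.1]oct-6-en-3-one (racemic; 1S,5R enantiomer drawn)
Conditions: Zn–Cu couple, NH4Cl, MeOH, 0 °C to rt
Reagents that add atoms: none
Why: Reductive dechlorination of the α-chloro ketone units by zinc through zinc enolates, in a near-neutral ammonium chloride buffer that leaves the enol MOM ether intact.

Step 6
Reactants: 8 oxabicyclic enol ether ketone
Product: 9 7-endo-(methoxymethoxy)-1-methyl-8-oxabicyclo[3.2.1]octan-3-one (racemic; 1S,5S,7S enantiomer drawn)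
Conditions: H2 (1 atm), 10% Pd on carbon, Et3N (trace), EtOAc, rt
Reagents that add atoms: none
Why: Heterogeneous hydrogenation delivers hydrogen to the enol-ether double bond from the open exo face (the endo face is covered by the ketone bridge), so the OMOM group ends endo, which is the C1 configuration of the target.

Step 7
Reactants: 9 racemic saturated ketone
Product: 10 trimethylsilyl enol ether of the (1S,5S,7S) ketone with the double bond toward the CH bridgehead (C4=C8), enantioenriched
Conditions: C2-symmetric LiN[CH(CH3)Ph]2 (0.5 equiv; whichever enantiomer selects the 1S,5S,7S ketone), LiCl, Me3SiCl (present from the start), THF, −100 °C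
Reagents that add atoms: chlorotrimethylsilane, C[Si](C)(C)Cl
Why: Kinetic resolution by enantioselective deprotonation with a chiral lithium amide under internal silyl quench: the base removes the axial C4 hydrogen of the drawn enantiomer, whereas in the mirror-image ketone its preferred hydrogen lies at C9 beside the methyl-bearing bridgehead and is shielded, so that enantiomer stays as ketone and is separated from silyl enol ether 10.

Step 8
Reactants: 10 enantioenriched silyl enol ether
Product: 12 (1S,4S,5S,7S)-7-(methoxymethoxy)-1,4-dimethyl-8-oxabicyclo[3.2.1]octan-3-one, via lithium enolate 11 (not isolated)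
Conditions: MeLi, THF, 0 °C; then MeI, DMPU, −78 °C to −20 °C
Reagents that add atoms: iodomethane, CI
Why: Cleavage of the silyl enol ether with MeLi releases the regiodefined lithium enolate with no ketone present as proton source, and C-alkylation with MeI occurs on the exo face at C4; the new centre does not matter because step 9 makes it trigonal again.

Step 9
Reactants: 12 C4-methyl ketone
Product: 13 tetrasubstituted C4=C8 trimethylsilyl enol ether of 12
Conditions: Me3SiCl, NaI, Et3N, MeCN, rt
Reagents that add atoms: chlorotrimethylsilane, C[Si](C)(C)Cl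
Why: Thermodynamic silyl enol ether formation under equilibrating, amine-buffered Me3SiI conditions favours the tetrasubstituted C4=C8 isomer over the C8=C9 isomer next to the quaternary bridgehead.

Step 10
Reactants: 14 (S)-but-3-ene-1,2-diol
Product: 15 (4S)-2-(4-methoxyphenyl)-4-vinyl-1,3-dioxolane (acetal epimers)
Conditions: 4-MeOC6H4CH(OMe)2, PPTS (cat.), CH2Cl2, rt
Reagents that add atoms: 4-methoxybenzaldehyde dimethyl acetal, COc1ccc(C(OC)OC)cc1
Why: Acid-catalysed transacetalisation ties both hydroxyls into the 4-methoxybenzylidene acetal without touching the allylic stereocentre (the acetal carbon forms as an inconsequential epimer mixture).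

Step 11
Reactants: 15 4-methoxybenzylidene acetal
Product: 16 (S)-2-(4-methoxybenzyloxy)but-3-en-1-ol
Conditions: i-Bu2AlH, CH2Cl2, −78 °C to 0 °C; aqueous work-up
Reagents that add atoms: none
Why: Regioselective reductive opening of the benzylidene-type acetal: the aluminium hydride binds the less hindered primary oxygen and cleaves its C–O bond, so the PMB ether stays on the secondary oxygen and the primary alcohol is freed.

Step 12
Reactants: 16 (S)-2-(4-methoxybenzyloxy)but-3-en-1-ol; 17 methyl 2-(acetoxymethyl)acrylate
Product: 18 methyl (2E,4S)-2-(acetoxymethyl)-5-hydroxy-4-(4-methoxybenzyloxy)pent-2-enoate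
Conditions: second-generation Hoveyda–Grubbs catalyst [RuCl2(H2IMes)(=CH-C6H4-2-O-i-Pr)] (10 mol%), 17 (5 equiv), toluene, 60 °C
Reagents that add atoms: none
Why: Olefin cross-metathesis of the terminal alkene with the 1,1-disubstituted acrylate used in excess; the trisubstituted enoate should form with C6 trans to the ester (E) for steric reasons and the C6 stereocentre is not involved.

Step 13
Reactants: 18 hydroxy enoate
Product: 19 methyl (2E,4S)-2-(acetoxymethyl)-4-(4-methoxybenzyloxy)-5-oxopent-2-enoate
Conditions: Dess–Martin periodinane, NaHCO3, CH2Cl2, 0 °C; used at once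
Reagents that add atoms: none
Why: Dess–Martin oxidation of the primary alcohol under bicarbonate-buffered, non-basic conditions, so the α-alkoxy β,γ-unsaturated aldehyde should form without epimerisation at C6 and is carried on immediately.

Step 14
Reactants: 13 tetrasubstituted silyl enol ether; 19 aldehyde
Product: 20 aldol adduct: ketone 12 with C4 now quaternary (methyl endo) and bearing on its exo face the chain CH(OH)–CH(OPMB)–CH=C(CH2OAc)CO2Me (C5–OH and C6–OPMB syn; C6 as in 19; 2E enoate)
Conditions: MgBr2·OEt2 (3 equiv), CH2Cl2, −78 °C to −30 °C; aq. citric acid work-up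
Reagents that add atoms: none
Why: Chelation-controlled Mukaiyama aldol addition: magnesium bridges the aldehyde and PMB-ether oxygens so the nucleophile attacks the aldehyde face opposite C7 (5,6-syn), while the bicyclic enol ether reacts at C4 on its exo face, which sets the quaternary centre with C5 axial and the methyl endo; adducts from any residual wrong enantiomer of 13 are diastereomers and are removed here.

Step 15
Reactants: 20 aldol adduct
Product: 21 C5 methanesulfonate of 20
Conditions: MsCl, Et3N, CH2Cl2, −10 °C
Reagents that add atoms: methanesulfonyl chloride, CS(=O)(=O)Cl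
Why: Sulfonylation (via sulfene) of the only free hydroxyl; the quaternary C4 rules out β-elimination of the β-mesyloxy ketone.

Step 16
Reactants: 21 keto mesylate
Product: 23 tricyclic tertiary C8 alcohol: cyclopentane C4–C5–C6–C7–C8 cis-fused to the oxabicycle with O8 endo and C5–OMs cis to C3 and C6–OPMB trans to it and C7 bearing C(=CH2)CO2Me trans to O6 and O8, via cyclised samarium enolate 22 (not isolated)
Conditions: SmI2 (divalent samarium, 2.2 equiv), t-BuOH (2 equiv), THF, −78 °C
Reagents that add atoms: none
Why: SmI2-mediated ketyl–olefin cyclisation (5-exo-trig, C8 onto C7) followed by expulsion of acetate from the trivalent samarium ester enolate to give the C11=C13 methylene; the tether anchored on the axial C5 forces bond formation on the exo face of the ketone (cis ring fusion, O8 endo), and C7 is set with C11 anti to the ketyl oxygen and to the C6 ether (allylic strain places H6 in the enoate plane), an arrangement that also makes lactonisation onto O8 impossible.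

Step 17
Reactants: 23 tricyclic hydroxy mesylate
Product: 25 methyl (4Z)-1-(methoxymethoxy)-6-(4-methoxybenzyloxy)-8-oxo-3,10-epoxygermacra-4,11(13)-dien-12-oate (C1 C3 C6 C7 C10 arranged as in the target), via potassium alkoxide 24 (not isolated)
Conditions: KN(SiMe3)2 (1.0 equiv, added slowly), THF, −78 °C to −40 °C; AcOH quench at −78 °C
Reagents that add atoms: none
Why: Deprotonation of the tertiary C8 hydroxyl gives alkoxide 24, and in the conformer with the mesylate pseudo-equatorial (C8 tipped toward the oxygen bridge, which also takes the alkoxide out of the endo pocket) an oxygen lone pair, the C4–C8 bond and the C5–O bond are anti-periplanar, so C8=O and C4=C5 form while C4–C8 breaks and mesylate leaves in one concerted heterolytic step. The closest known reaction type is the Wharton-type Grob fragmentation of cyclic 1,3-diol monosulfonates to medium-ring alkenyl ketones. No ring is closed by bond formation: cleaving the bond shared by the cyclopentane and the seven-membered carbocycle merges them into the ten-membered ring, still bridged by oxygen between C3 and C10, with release of the strain of the fused bicycle. No new stereocentre arises; the stereogenic element formed is the C4=C5 alkene, whose geometry is fixed by the substrate because the mesylate is cis to C3 and trans to the C15 methyl on the cyclopentane, so anti-periplanar cleavage places C3 and C6 cis (4Z). The selectivity needed is fragmentation over elimination, substitution and enolisation of the product: C4 is quaternary and H6 is syn to the mesylate (no E2), oxetane closure would need a prohibitively strained cage, and one equivalent of base at low temperature with a cold acidic quench protects the acidic C7 hydrogen and the β-alkoxy group of the product.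

Step 18
Reactants: 25 cyclodecenone PMB ether
Product: 26 methyl (4Z)-6-hydroxy-1-(methoxymethoxy)-8-oxo-3,10-epoxygermacra-4,11(13)-dien-12-oate
Conditions: DDQ, CH2Cl2/pH 7 buffer, 0 °C
Reagents that add atoms: none
Why: Oxidative removal of the PMB ether by DDQ (hydride abstraction to the benzylic oxocarbenium ion and hydrolysis) in buffered medium; the MOM ether, the alkenes and the ketone are inert.

Step 19
Reactants: 26 hydroxy ester
Product: 27 (4Z)-1-(methoxymethoxy)-8-oxo-3,10-epoxygermacra-4,11(13)-dien-12,6-olide (trans-fused lactone)
Conditions: CSA (cat.), CH2Cl2, rt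
Reagents that add atoms: none
Why: Acid-catalysed lactonisation (intramolecular transesterification) of the γ-hydroxy ester closes the trans-fused α-methylene-γ-butyrolactone with C6 and C7 already in place; the C8 ketone offers no competing nucleophile and the MOM ether tolerates catalytic acid in an aprotic solvent.

Step 20
Reactants: 27 8-oxo lactone
Product: 28 (4Z,8R)-8-hydroxy-1-(methoxymethoxy)-3,10-epoxygermacra-4,11(13)-dien-12,6-olide
Conditions: (S)-2-methyl-CBS-oxazaborolidine (1 equiv), catecholborane (2 equiv), toluene, −78 °C; aqueous work-up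
Reagents that add atoms: none
Why: Corey–Bakshi–Shibata reduction: the oxazaborolidine binds the ketone with the branched C7 side as the large substituent and directs hydride to the face that gives the 8R alcohol, and catecholborane at −78 °C does not reduce the conjugated lactone.

Step 21
Reactants: 28 8R alcohol; 29 angelic acid
Product: 31 8-O-angeloyl derivative of 28 (MOM ether of the target), via mixed anhydride 30 (not isolated)
Conditions: 29, 2,4,6-trichlorobenzoyl chloride, Et3N, toluene, rt; then 28, 75 °C
Reagents that add atoms: none
Why: Yamaguchi-type mixed-anhydride esterification run without a nucleophilic pyridine catalyst, since such catalysts add to the angeloyl unit and isomerise it to the E (tigloyl) ester; acylation occurs with retention at C8.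

Step 22
Reactants: 31 angelate MOM ether
Product: 33 CNP0213894.1 (1S,3S,4Z,6R,7R,8R,10S)-8-angeloyloxy-1-hydroxy-3,10-epoxygermacra-4,11(13)-dien-12,6-olide, via bromomethyl ether 32 (not isolated)
Conditions: Me2BBr, CH2Cl2, −78 °C; then sat. aq. NaHCO3/THF
Reagents that add atoms: none
Why: Acetal cleavage with Me2BBr at −78 °C (bromide transfer to the boron-activated MOM group, then hydrolysis of bromomethyl ether 32 on work-up) is a thiol-free MOM removal, chosen because thiols would add to the α-methylene lactone; the esters, the lactone and the ether bridge should be untouched at this temperature.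

**Compound list**

1 | 2-methyltetrahydrofuran-3-one (racemic) | CC1OCCC1=O | starting material
2 | 2-methyl-3-(trimethylsilyloxy)-2,5-dihydrofuran (racemic) | CC1OCC=C1O[Si](C)(C)C | intermediate
3 | 2-methylfuran-3(2H)-one (racemic) | CC1OC=CC1=O | intermediate
4 | 3-(methoxymethoxy)-2-methylfuran | Cc1occc1OCOC | intermediate
5 | 1,1,3-trichloroacetone | ClCC(=O)C(Cl)Cl | starting material
6 | 1,3-dichloro-2-oxidoallyl cation | Cl[CH+]C([O-])=CCl | intermediate
7 | 2,4-dichloro-7-(methoxymethoxy)-1-methyl-8-oxabicyclo[3.2.1]oct-6-en-3-one (racemic, chloro epimers) | O=C1C(Cl)[C@@H]2C=C(OCOC)[C@](C)(C1Cl)O2 | intermediate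
8 | 7-(methoxymethoxy)-1-methyl-8-oxabicyclo[3.2.1]oct-6-en-3-one (racemic, 1S,5R drawn) | O=C1C[C@@H]2C=C(OCOC)[C@](C)(C1)O2 | intermediate
9 | 7-endo-(methoxymethoxy)-1-methyl-8-oxabicyclo[3.2.1]octan-3-one (racemic, 1S,5S,7S drawn) | O=C1C[C@@H]2C[C@H](OCOC)[C@](C)(C1)O2 | intermediate
10 | trimethylsilyl enol ether of (1S,5S,7S)-9, C4=C8 | C[Si](C)(C)OC1=C[C@@H]2C[C@H](OCOC)[C@](C)(C1)O2 | intermediate
11 | lithium enolate from 10 | [Li]OC1=C[C@@H]2C[C@H](OCOC)[C@](C)(C1)O2 | intermediate
12 | (1S,4S,5S,7S)-7-(methoxymethoxy)-1,4-dimethyl-8-oxabicyclo[3.2.1]octan-3-one | O=C1[C@@H](C)[C@@H]2C[C@H](OCOC)[C@](C)(C1)O2 | intermediate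
13 | tetrasubstituted C4=C8 trimethylsilyl enol ether of 12 | C[Si](C)(C)OC1=C(C)[C@@H]2C[C@H](OCOC)[C@](C)(C1)O2 | intermediate
14 | (S)-but-3-ene-1,2-diol | OC[C@@H](O)C=C | starting material
15 | (4S)-2-(4-methoxyphenyl)-4-vinyl-1,3-dioxolane (acetal epimers) | C=C[C@H]1COC(c2ccc(OC)cc2)O1 | intermediate
16 | (S)-2-(4-methoxybenzyloxy)but-3-en-1-ol | OC[C@@H](OCc1ccc(OC)cc1)C=C | intermediate
17 | methyl 2-(acetoxymethyl)acrylate | C=C(COC(C)=O)C(=O)OC | starting material
18 | methyl (2E,4S)-2-(acetoxymethyl)-5-hydroxy-4-(4-methoxybenzyloxy)pent-2-enoate | OC[C@@H](OCc1ccc(OC)cc1)/C=C(\COC(C)=O)C(=O)OC | intermediate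
19 | methyl (2E,4S)-2-(acetoxymethyl)-4-(4-methoxybenzyloxy)-5-oxopent-2-enoate | O=C[C@@H](OCc1ccc(OC)cc1)/C=C(\COC(C)=O)C(=O)OC | intermediate
20 | aldol adduct with quaternary C4 (chain exo, methyl endo), 5,6-syn C5–OH / C6–OPMB | COC(=O)/C(COC(C)=O)=C/[C@H](OCc1ccc(OC)cc1)[C@@H](O)[C@@]4(C)[C@@H]3C[C@H](OCOC)[C@](C)(CC4=O)O3 | intermediate
21 | C5 methanesulfonate of 20 | COC(=O)/C(COC(C)=O)=C/[C@H](OCc1ccc(OC)cc1)[C@@H](OS(C)(=O)=O)[C@@]4(C)[C@@H]3C[C@H](OCOC)[C@](C)(CC4=O)O3 | intermediate
22 | cyclised trivalent samarium alkoxide ester enolate | COC(O[Sm](I)I)=C(COC(C)=O)[C@H]5[C@H](OCc1ccc(OC)cc1)[C@@H](OS(C)(=O)=O)[C@@]4(C)[C@@H]3C[C@H](OCOC)[C@](C)(C[C@]45O[Sm](I)I)O3 | intermediate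
23 | tricyclic tertiary C8 alcohol with C5 mesylate and C7 exo-methylene ester (all-trans cyclopentane, O8 endo) | C=C(C(=O)OC)[C@H]5[C@H](OCc1ccc(OC)cc1)[C@@H](OS(C)(=O)=O)[C@@]4(C)[C@@H]3C[C@H](OCOC)[C@](C)(C[C@]45O)O3 | intermediate
24 | potassium alkoxide of 23 | C=C(C(=O)OC)[C@H]5[C@H](OCc1ccc(OC)cc1)[C@@H](OS(C)(=O)=O)[C@@]4(C)[C@@H]3C[C@H](OCOC)[C@](C)(C[C@]45[O-])O3.[K+] | intermediate
25 | methyl (4Z)-1-(methoxymethoxy)-6-(4-methoxybenzyloxy)-8-oxo-3,10-epoxygermacra-4,11(13)-dien-12-oate | C=C(C(=O)OC)[C@H]2[C@H](OCc1ccc(OC)cc1)/C=C(/C)[C@@H]3C[C@H](OCOC)[C@](C)(CC2=O)O3 | intermediate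
26 | methyl (4Z)-6-hydroxy-1-(methoxymethoxy)-8-oxo-3,10-epoxygermacra-4,11(13)-dien-12-oate | C=C(C(=O)OC)[C@H]2[C@H](O)/C=C(/C)[C@@H]3C[C@H](OCOC)[C@](C)(CC2=O)O3 | intermediate
27 | (4Z)-1-(methoxymethoxy)-8-oxo-3,10-epoxygermacra-4,11(13)-dien-12,6-olide | C=C1C(=O)O[C@@H]2/C=C(/C)[C@@H]3C[C@H](OCOC)[C@](C)(CC(=O)[C@@H]12)O3 | intermediate
28 | (4Z,8R)-8-hydroxy-1-(methoxymethoxy)-3,10-epoxygermacra-4,11(13)-dien-12,6-olide | C=C1C(=O)O[C@@H]2/C=C(/C)[C@@H]3C[C@H](OCOC)[C@](C)(C[C@@H](O)[C@@H]12)O3 | intermediate
29 | angelic acid, (Z)-2-methylbut-2-enoic acid | C/C=C(/C)C(=O)O | starting material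
30 | angelic 2,4,6-trichlorobenzoic mixed anhydride | C/C=C(/C)C(=O)OC(=O)c1c(Cl)cc(Cl)cc1Cl | intermediate
31 | 8-O-angeloyl derivative of 28 (1-O-MOM ether of the target) | C=C1C(=O)O[C@@H]2/C=C(/C)[C@@H]3C[C@H](OCOC)[C@](C)(C[C@@H](OC(=O)/C(C)=C\C)[C@@H]12)O3 | intermediate
32 | 1-O-bromomethyl ether of the target | C=C1C(=O)O[C@@H]2/C=C(/C)[C@@H]3C[C@H](OCBr)[C@](C)(C[C@@H](OC(=O)/C(C)=C\C)[C@@H]12)O3 | intermediate
33 | CNP0213894.1, (1S,3S,4Z,6R,7R,8R,10S)-8-angeloyloxy-1-hydroxy-3,10-epoxygermacra-4,11(13)-dien-12,6-olide | C=C1C(=O)O[C@@H]2/C=C(/C)[C@@H]3C[C@H](O)[C@](C)(C[C@@H](OC(=O)/C(C)=C\C)[C@@H]12)O3 | target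

**Step count and risks**

Total step count: 22. Longest linear sequence: 18 steps (steps 1–9, then 14–22); the aldehyde branch (steps 10–13) joins at step 14.

Steps most likely to fail:

Step 14. The hindered tetrasubstituted enol ether may add slowly, giving the labile aldehyde time to epimerise at C6 or to slip into conjugation. Its ester and acetate oxygens may also compete with the PMB oxygen for magnesium, so that chelation control and hence the C5 configuration erode. The fallback stages the side chain. It sets out from alcohol 16, which Dess–Martin oxidation converts to (S)-2-(4-methoxybenzyloxy)but-3-enal F1, a simple α-alkoxy aldehyde with a single chelation site. The same MgBr2·OEt2-mediated Mukaiyama aldol with 13 should then give the vinyl aldol adduct F2. Cross-metathesis of F2 with 17 (second-generation Hoveyda–Grubbs catalyst) installs the acetoxymethyl acrylate and comes back to the route at 20.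

Step 16. Electron transfer may go to the enoate or the allylic acetate faster than to the hindered ketone, giving reduction or loss of acetate without ring closure. The trivalent samarium alkoxide may also fragment early, so that the newly formed ketone is reduced further. The fallback replaces the reductive cascade by a radical chain followed by a separate elimination. It sets out from 21: Bu3SnH with AIBN in benzene at 80 °C should effect O-stannyl ketyl 5-exo cyclisation onto the enoate with the same anti preference, giving after hydrolytic work-up the saturated acetoxymethyl ester F3 (C11 epimers). DBU in CH2Cl2 then eliminates acetic acid (E1cB) to form the exo-methylene ester and comes back to the route at 23.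

Step 17. Proton transfer from the newly formed ketone (acidic C7 hydrogen) to alkoxide that has not yet fragmented may stall conversion, and the resulting enolate may expel the C6 ether or scramble C7. The conformer with the mesylate pseudo-equatorial may also be reached only slowly at low temperature. The fallback unmasks the alkoxide from a silyl ether in a medium free of hydroxyl protons. It sets out from 23, which 1-(trimethylsilyl)imidazole converts to the C8 trimethylsilyl ether F4. Bu4NF (1 equiv) in THF at −78 °C then strips silicon and the same fragmentation follows at once, molecule by molecule, coming back to the route at 25.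

**Further compounds**

F1 | step 14 | (S)-2-(4-methoxybenzyloxy)but-3-enal | O=C[C@@H](OCc1ccc(OC)cc1)C=C
F2 | step 14 | vinyl aldol adduct (as 20 with CH=CH2 in place of the acrylate unit) | C=C[C@H](OCc1ccc(OC)cc1)[C@@H](O)[C@@]4(C)[C@@H]3C[C@H](OCOC)[C@](C)(CC4=O)O3
F3 | step 16 | tricyclic C8 alcohol with C5 mesylate and CH(CH2OAc)CO2Me on C7 (C11 epimers) | COC(=O)C(COC(C)=O)[C@H]5[C@H](OCc1ccc(OC)cc1)[C@@H](OS(C)(=O)=O)[C@@]4(C)[C@@H]3C[C@H](OCOC)[C@](C)(C[C@]45O)O3
F4 | step 17 | C8 O-trimethylsilyl ether of 23 | C=C(C(=O)OC)[C@H]5[C@H](OCc1ccc(OC)cc1)[C@@H](OS(C)(=O)=O)[C@@]4(C)[C@@H]3C[C@H](OCOC)[C@](C)(C[C@]45O[Si](C)(C)C)O3
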